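## The problem

Compound 20 is built from two C6–C3–C6 units: an upper 7,4'-dihydroxyflavan (U) and a lower epiafzelechin (L), joined by a single bond from the sp3 carbon U-C4 to the aromatic carbon L-C8 (flavonoid numbering in each unit). Its four stereocentres fall into two pairs: U-C2 (S) and U-C4 (R) are 1,3-related and trans, while L-C2 (R) and L-C3 (R) are vicinal and cis. Each relationship is the less stable one in its ring, so neither can be reached by equilibration. The pairs are separated by a rotating aryl–alkyl bond, so neither can steer the other. U has no substituent at C3, so a flavan-4-yl cation has no neighbouring group to decide the face of attack at U-C4, and L-C6 and L-C8 of ring D are electronically alike. The six phenols are oxidation-prone. The benzylic ethers U-C2–O1 and L-C2–O1 lie para to an oxygenated aryl group and ionise in acid, with ring opening and epimerisation, and U-C4 is doubly benzylic. Global benzyl protection, mild Lewis acids and a final hydrogenolysis are therefore indicated. The enabling feature is ring D: L-O1 is flanked by L-C8, which carries U-C4, and by L-C4a. L-C4a lies ortho to L-O1, ortho to the L-C5 oxygen and para to the L-C7 oxygen, so it is the most nucleophilic carbon of the ring. A three-atom chain hung on L-O1 and ending in a terminal epoxide can reach only L-C4a.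

## Retrosynthesis

**20 ⇒ 19.** All five phenols are masked as benzyl ethers and the L-3 hydroxyl stays free. No C–C or C–O bond of the skeleton is touched in the last step; the forward reaction must cleave five O-benzyl groups without opening the two cyclic benzylic ethers.

**19 ⇒ 18 (key cut, L-C4–L-C4a).** The lower pyran is opened between L-C4 and L-C4a to the aryl ether 18, whose side chain ends in a terminal epoxide. Two neighbouring cuts were weighed against it. Cutting the interflavan bond U-C4–L-C8 leads to a cation/arene coupling with no control of the face at U-C4 or of L-C6 against L-C8. Cutting L-O1–L-C2 requires that L-C4–L-C4a be made first on a hindered phenol. In 18 the 4→8 connectivity is fixed by construction and both L stereocentres are already present. The forward step only has to direct ring D to the terminal epoxide carbon under a Lewis acid mild enough to spare the benzylic ethers.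

**18 ⇒ 14 + 17 (L-O1–L-C2).** The aryl ether is cut to phenol 14, the complete protected upper flavan, and epoxy alcohol 17, to be joined by a Mitsunobu reaction with inversion at the carbinol. The cis relationship in 19 requires the erythro epoxy alcohol, (S)-carbinol with (R)-oxirane. A threo isomer, as obtained by syn-dihydroxylation of an E-cinnamyl halide and ring closure, would after one inversion end in the 2,3-trans (afzelechin) series. The cut is convergent: all four stereocentres are set in two small fragments, and because 14 is a single enantiomer, any minor enantiomer of 17 ends up as a separable diastereomer of 18.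

**17 ⇒ 16 ⇒ 15.** The erythro epoxy alcohol is the direct product of a Sharpless kinetic resolution of the racemic aryl vinyl carbinol 16, which comes from aldehyde 15 and a vinyl Grignard reagent. This sets both L stereocentres in one step from an achiral aldehyde. A dihydroxylation route would give the wrong diastereomer and need an extra inversion.

**14 ⇒ 13 ⇒ 12 (U-O1–U-C2).** The ring D phenol of 14 is unmasked from allyl ether 13. Ring C of 13 is opened at O1–C2 to phenol alcohol 12, to be closed by an intramolecular Mitsunobu reaction with inversion. This places U-C2 under reagent control, independent of U-C4, which is the only secure way to the less stable 2,4-trans arrangement. The allyl group on ring D ensures that only the ring A phenol can cyclise.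

**12 ⇒ 11 ⇒ 10.** The ring A phenol of 12 is released from silyl ether 11, whose (R)-carbinol comes from ketone 10 by asymmetric transfer hydrogenation. An aryl ketone flanked by a methylene group is a standard substrate for this reduction.

**10 ⇒ 5 + 9 (U-C4–U-C4a).** The stereocentre U-C4 is traced to a catalytic asymmetric conjugate arylation of chalcone 5 with arylboronate 9. Bonding ring A rather than ring D in this step is preferred, because the boron partner then carries one ortho substituent only. A ring D boron reagent would have two ortho oxygens and would protodeboronate readily. The forward reaction must work on a β-carbon that carries a doubly ortho-substituted aryl group.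

**5 ⇒ 3 + 4; 3 ⇒ 2 ⇒ 1.** The chalcone is a Claisen–Schmidt product of aldehyde 3 and ketone 4. Aldehyde 3 comes from 1 by dibenzylation of the two more reactive hydroxyls (2) and allylation of the chelated one.

**9 ⇒ 8 ⇒ 7 ⇒ 6.** The boronate comes from phenol 6 by ortho-bromination (7), silylation (8) and Miyaura borylation.

## Roads not taken

**Alternative 1:** The cut removes both aryl bonds of U-C4 at once (U-C4–U-C4a and U-C4–L-C8). In the forward direction Pd2(dba)3 would join three components in a 1,1-diarylation to give A1: a terminal alkene that carries the U-C2 carbinol as a silyl ether, a ring A diazonium salt, and the boronic acid A2 of the benzylated lower unit. Its merit is convergence: the complete lower unit, ring A and the C3 chain meet in one step, and no ring has to be built on a hindered phenol afterwards. Its weak points are specific to this target. A2 has two ortho oxygens and would be slow to transmetalate and quick to protodeboronate. The palladium intermediate can also eliminate towards the silyloxy-bearing carbon. U-C4 is created from a π-benzyl species whose only bias is a remote 1,3-related silyloxy group, so a mixture of C4 epimers must be expected. In step count this road is better than the chosen one. The chosen plan sets against it that every stereocentre is fixed by its own reagent-controlled operation and that no doubly ortho-substituted boron reagent is needed.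

**Alternative 2:** Ring C of U is cut at O1–C8a by a retro-Baeyer–Villiger step. Forward, a buffered peracid would convert the 3-arylindan-1-one A4 into the dihydrocoumarin A3 by aryl migration. Its merit is that the U-C4 stereocentre would come from well-developed asymmetric 3-arylindanone chemistry, and that the lactone holds the ring A oxygen in place. Its weak points are three. The ring A oxygen is meta to the migrating carbon, so aryl migration is not assisted and methylene migration competes. The peracid meets four electron-rich benzyloxy arenes. After the key step, U-C2 and its aryl group are still missing and need the same aryl addition, asymmetric reduction and inverting ring closure as in the chosen plan. The alternative is equal to the chosen plan in the control of U-C4 and worse in length and chemoselectivity. It also needs the intact lower unit early, whereas the chosen plan builds L from a simple aldehyde.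

**Alternative 3:** The lower pyran is cut at L-O1–L-C2. Forward, a sulfonic acid would make the free ring D phenol of the cis-epoxide A6 attack the benzylic epoxide carbon with inversion to give A5. Its merits are real. The labile benzylic ether is formed last and is never exposed to a Lewis acid, the inversion is stereospecific, and the pivalate on the L-4' oxygen damps ionisation. In this respect it is better than the chosen plan. Its weak points lie before the key step. The L-C4–L-C4a bond must first be made on a hindered phenol, in competition with L-C6, and with a Z-alkene. The cis-epoxide must be set by catalyst control on a large intermediate that already carries the U stereocentres. The electron-poor aryl group that protects the benzylic site also lowers the preference for 6-endo over 5-exo opening. The chosen plan sets against this that regiochemistry on ring D is fixed by the tether and that both L stereocentres arrive in a small fragment that can be purified before coupling.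

Key step: step 15

Assumption: the sense of induction of the chiral catalysts in steps 7, 8 and 13 is assigned by analogy with the accepted models for these reaction types and would be confirmed by correlation on the first run.

## Route

Step 1
Reactants: 1 2,4,6-trihydroxybenzaldehyde
Product: 2 2,4-bis(benzyloxy)-6-hydroxybenzaldehyde
Conditions: BnBr (2.05 equiv), K2CO3, DMF, rt
Reagents that add atoms: benzyl bromide, BrCc1ccccc1
Why: Williamson etherification; the 4-hydroxyl and one ortho hydroxyl are alkylated, while the remaining ortho hydroxyl is held in a hydrogen bond to the carbonyl oxygen and reacts much more slowly, so limiting the halide should stop at the dibenzyl ether.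

Step 2
Reactants: 2 2,4-bis(benzyloxy)-6-hydroxybenzaldehyde
Product: 3 2-(allyloxy)-4,6-bis(benzyloxy)benzaldehyde
Conditions: allyl bromide, K2CO3, DMF, 60 °C
Reagents that add atoms: allyl bromide, C=CCBr
Why: Williamson etherification of the chelated phenol under forcing conditions; the allyl group is base-stable and can later be removed with palladium without touching benzyl ethers.

Step 3
Reactants: 3 2-(allyloxy)-4,6-bis(benzyloxy)benzaldehyde; 4 4'-benzyloxyacetophenone
Product: 5 (E)-3-[2-(allyloxy)-4,6-bis(benzyloxy)phenyl]-1-[4-(benzyloxy)phenyl]prop-2-en-1-one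
Conditions: KOH, EtOH–THF, rt
Reagents that add atoms: none
Why: Claisen–Schmidt condensation of a non-enolisable aldehyde with a methyl ketone; dehydration of the aldol gives the conjugated E-enone, and 2,4,6-trialkoxybenzaldehydes are established partners.

Step 4
Reactants: 6 3-(benzyloxy)phenol
Product: 7 5-(benzyloxy)-2-bromophenol
Conditions: NBS, i-Pr2NH (cat.), CH2Cl2, −78 °C → 0 °C
Reagents that add atoms: N-bromosuccinimide, O=C1CCC(=O)N1Br
Why: Amine-mediated ortho-selective bromination of a phenol; of the two ortho positions the one para to the benzyloxy group is the more activated and the less hindered.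

Step 5
Reactants: 7 5-(benzyloxy)-2-bromophenol
Product: 8 [5-(benzyloxy)-2-bromophenoxy]tri(propan-2-yl)silane
Conditions: i-Pr3SiCl, imidazole, DMF, rt
Reagents that add atoms: chlorotriisopropylsilane, CC(C)[Si](Cl)(C(C)C)C(C)C
Why: Silylation of the phenol; the triisopropylsilyl ether withstands the aqueous base of step 7 and is later removed by fluoride without acid, orthogonal to the allyl and benzyl ethers.

Step 6
Reactants: 8 [5-(benzyloxy)-2-bromophenoxy]tri(propan-2-yl)silane
Product: 9 [5-(benzyloxy)-2-(4,4,5,5-tetramethyl-1,3,2-dioxaborolan-2-yl)phenoxy]tri(propan-2-yl)silane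
Conditions: B2pin2, Pd(dppf)Cl2 (cat.), KOAc, dioxane, 85 °C
Reagents that add atoms: bis(pinacolato)diboron, CC1(C)OB(OC1(C)C)B1OC(C)(C)C(C)(C)O1
Why: Miyaura borylation of an aryl bromide; the palladium route avoids an ortho-lithiated aryl silyl ether and its silyl migration.

Step 7
Reactants: 5 (E)-3-[2-(allyloxy)-4,6-bis(benzyloxy)phenyl]-1-[4-(benzyloxy)phenyl]prop-2-en-1-one; 9 [5-(benzyloxy)-2-(4,4,5,5-tetramethyl-1,3,2-dioxaborolan-2-yl)phenoxy]tri(propan-2-yl)silane
Product: 10 (3R)-3-[2-(allyloxy)-4,6-bis(benzyloxy)phenyl]-1-[4-(benzyloxy)phenyl]-3-{4-(benzyloxy)-2-[(triisopropylsilyl)oxy]phenyl}propan-1-one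
Conditions: [RhCl(C2H4)2]2 (2.5 mol %), (1S,4S)-2,5-diphenylbicyclo[2.2.2]octa-2,5-diene (5.5 mol %), KOH (aq), dioxane–H2O, 50 °C
Reagents that add atoms: none
Why: Hayashi–Miyaura asymmetric conjugate arylation: the aryl–rhodium species formed by transmetalation inserts the enone and the rhodium enolate is hydrolysed; the chiral diene is the enantiomer expected to deliver the aryl group to the Si face of C-β, which gives the (R) centre that becomes U-C4, and the two ortho oxygens twist ring D out of conjugation so that C-β keeps its electrophilicity.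

Step 8
Reactants: 10 (3R)-3-[2-(allyloxy)-4,6-bis(benzyloxy)phenyl]-1-[4-(benzyloxy)phenyl]-3-{4-(benzyloxy)-2-[(triisopropylsilyl)oxy]phenyl}propan-1-one
Product: 11 (1R,3R)-3-[2-(allyloxy)-4,6-bis(benzyloxy)phenyl]-1-[4-(benzyloxy)phenyl]-3-{4-(benzyloxy)-2-[(triisopropylsilyl)oxy]phenyl}propan-1-ol
Conditions: RuCl[(R,R)-TsDPEN](p-cymene) (2 mol %), HCO2H–Et3N (5:2), CH2Cl2, 30 °C
Reagents that add atoms: none
Why: Noyori-type asymmetric transfer hydrogenation of an aryl alkyl ketone; the (R,R) catalyst gives the (R) carbinol by reagent control, and the conditions leave the allyl ether and the benzyl ethers untouched, which a borane reduction would not guarantee for the allyl group.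

Step 9
Reactants: 11 (1R,3R)-3-[2-(allyloxy)-4,6-bis(benzyloxy)phenyl]-1-[4-(benzyloxy)phenyl]-3-{4-(benzyloxy)-2-[(triisopropylsilyl)oxy]phenyl}propan-1-ol
Product: 12 5-(benzyloxy)-2-{(1R,3R)-1-[2-(allyloxy)-4,6-bis(benzyloxy)phenyl]-3-[4-(benzyloxy)phenyl]-3-hydroxypropyl}phenol
Conditions: TBAF, AcOH, THF, 0 °C
Reagents that add atoms: none
Why: Fluoride cleavage of the aryl silyl ether under buffered, non-acidic conditions, so that the benzylic alcohol is not ionised and only the ring A phenol is set free.

Step 10
Reactants: 12 5-(benzyloxy)-2-{(1R,3R)-1-[2-(allyloxy)-4,6-bis(benzyloxy)phenyl]-3-[4-(benzyloxy)phenyl]-3-hydroxypropyl}phenol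
Product: 13 (2S,4R)-4-[2-(allyloxy)-4,6-bis(benzyloxy)phenyl]-7-(benzyloxy)-2-[4-(benzyloxy)phenyl]chromane
Conditions: PPh3, DIAD, THF, 0 °C → rt
Reagents that add atoms: none
Why: Intramolecular Mitsunobu etherification, a known flavan ring closure; the ring A phenol displaces the activated carbinol with inversion, turning the (R) alcohol into (S)-U-C2 and giving the 2,4-trans flavan, while any leakage through a benzylic ion pair would give the separable 2,4-cis diastereomer.

Step 11
Reactants: 13 (2S,4R)-4-[2-(allyloxy)-4,6-bis(benzyloxy)phenyl]-7-(benzyloxy)-2-[4-(benzyloxy)phenyl]chromane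
Product: 14 3,5-bis(benzyloxy)-2-{(2S,4R)-7-(benzyloxy)-2-[4-(benzyloxy)phenyl]chroman-4-yl}phenol
Conditions: Pd(PPh3)4 (5 mol %), morpholine, THF, rt
Reagents that add atoms: none
Why: Tsuji–Trost-type deallylation: zerovalent palladium ionises the aryl allyl ether to a π-allyl complex that morpholine traps, under neutral conditions that leave the benzyl ethers and the flavan stereocentres unchanged.

Step 12
Reactants: 15 4-(benzyloxy)benzaldehyde
Product: 16 rac-1-[4-(benzyloxy)phenyl]prop-2-en-1-ol
Conditions: vinylmagnesium bromide, THF, −78 °C → 0 °C; aq. NH4Cl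
Reagents that add atoms: vinylmagnesium bromide, C=C[Mg]Br
Why: Grignard addition to an aromatic aldehyde; a neutral ammonium chloride work-up avoids allylic transposition of the electron-rich carbinol.

Step 13
Reactants: 16 rac-1-[4-(benzyloxy)phenyl]prop-2-en-1-ol
Product: 17 (S)-[4-(benzyloxy)phenyl][(2R)-oxiran-2-yl]methanol
Conditions: Ti(Oi-Pr)4 (10 mol %), L-(+)-DIPT (15 mol %), t-BuOOH (0.45 equiv), 4 Å MS, CH2Cl2, −20 °C
Reagents that add atoms: tert-butyl hydroperoxide, CC(C)(C)OO
Why: Sharpless kinetic resolution: with L-(+)-DIPT the titanium tartrate complex epoxidises the (R) enantiomer of 16 much faster and delivers oxygen anti to the aryl group, which gives the erythro epoxy alcohol with (S) carbinol and (R) oxirane carbons; the oxidant is limited so that conversion stays below one half, and unreacted (S)-16 is removed by chromatography.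

Step 14
Reactants: 14 3,5-bis(benzyloxy)-2-{(2S,4R)-7-(benzyloxy)-2-[4-(benzyloxy)phenyl]chroman-4-yl}phenol; 17 (S)-[4-(benzyloxy)phenyl][(2R)-oxiran-2-yl]methanol
Product: 18 (2S,4R)-7-(benzyloxy)-2-[4-(benzyloxy)phenyl]-4-[2,4-bis(benzyloxy)-6-{(R)-[4-(benzyloxy)phenyl][(2R)-oxiran-2-yl]methoxy}phenyl]chromane
Conditions: PPh3, DIAD, toluene, 0 °C → rt
Reagents that add atoms: none
Why: Mitsunobu etherification: the phenol of 14, which has only one ortho substituent, displaces the oxyphosphonium derivative of the secondary benzylic alcohol with inversion, so the (S) carbinol of 17 becomes (R)-L-C2 while the oxirane is untouched; a product of ionisation or of the minor enantiomer of 17 would be a diastereomer of 18 and is removed by chromatography.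

Step 15
Reactants: 18 (2S,4R)-7-(benzyloxy)-2-[4-(benzyloxy)phenyl]-4-[2,4-bis(benzyloxy)-6-{(R)-[4-(benzyloxy)phenyl][(2R)-oxiran-2-yl]methoxy}phenyl]chromane
Product: 19 (2R,3R)-5,7-bis(benzyloxy)-8-{(2S,4R)-7-(benzyloxy)-2-[4-(benzyloxy)phenyl]chroman-4-yl}-2-[4-(benzyloxy)phenyl]chroman-3-ol
Conditions: AuCl3 (5 mol %), AgOTf (15 mol %), 4 Å MS, ClCH2CH2Cl (0.01 M), 0 °C → rt
Reagents that add atoms: none
Why: AgOTf abstracts chloride from AuCl3, and the resulting cationic trivalent gold centre coordinates the epoxide oxygen of 18, the most Lewis-basic site of the molecule. Ring D then attacks the terminal epoxide carbon through L-C4a in an intramolecular Friedel–Crafts alkylation, the arenium ion loses its proton, and protonation of the gold alkoxide releases the catalyst and the free L-3 hydroxyl. The closest known reaction type is the gold-catalysed cycloalkylation of aryl glycidyl-type ethers to chroman-3-ols, which is known for 3,5-dialkoxyphenyl ethers of 1-aryl-2,3-epoxypropan-1-ols. The pyran ring of L closes in the 6-endo mode with respect to the epoxide, both epoxide carbons ending inside the new ring; 5-exo attack on the internal carbon is disfavoured because that carbon is more hindered and is inductively deactivated by the neighbouring aryloxy-bearing carbon. No stereocentre is created: L-C3 keeps the configuration of the oxirane carbon because its C–O bond is not broken, L-C2 is a spectator set in step 14, and the attacked carbon is a CH2 group. Site selectivity on the arene needs no control, since the tether from L-O1 reaches only L-C4a (L-C8 is quaternary and L-C6 is out of range), and L-C4a is also the most electron-rich carbon of ring D. The selectivity that must be secured is arene attack ahead of ionisation of the two para-benzyloxybenzylic C–O bonds (L-C2–O1 and U-C2–O1); low catalyst loading, low temperature, molecular sieves against adventitious acid and high dilution serve this, and the electron-withdrawing oxirane next to L-C2 disfavours a cation there.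

Step 16
Reactants: 19 (2R,3R)-5,7-bis(benzyloxy)-8-{(2S,4R)-7-(benzyloxy)-2-[4-(benzyloxy)phenyl]chroman-4-yl}-2-[4-(benzyloxy)phenyl]chroman-3-ol
Product: 20 (2R,3R)-8-[(2S,4R)-7-hydroxy-2-(4-hydroxyphenyl)chroman-4-yl]-2-(4-hydroxyphenyl)chromane-3,5,7-triol
Conditions: H2 (1 atm), Pd(OH)2/C, THF–MeOH, rt
Reagents that add atoms: none
Why: Hydrogenolysis of the five aryl benzyl ethers, the standard end game of benzylated flavan-3-ols; the acyclic O-benzyl groups are cleaved much faster than the two cyclic benzylic ethers, and the neutral medium spares the interflavan bond.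

## Compound list

1 | 2,4,6-trihydroxybenzaldehyde | O=Cc1c(O)cc(O)cc1O | starting material
2 | 2,4-bis(benzyloxy)-6-hydroxybenzaldehyde | O=Cc1c(O)cc(OCc2ccccc2)cc1OCc1ccccc1 | intermediate
3 | 2-(allyloxy)-4,6-bis(benzyloxy)benzaldehyde | O=Cc1c(OCC=C)cc(OCc2ccccc2)cc1OCc1ccccc1 | intermediate
4 | 4'-benzyloxyacetophenone | CC(=O)c1ccc(OCc2ccccc2)cc1 | starting material
5 | (E)-3-[2-(allyloxy)-4,6-bis(benzyloxy)phenyl]-1-[4-(benzyloxy)phenyl]prop-2-en-1-one | O=C(/C=C/c1c(OCC=C)cc(OCc2ccccc2)cc1OCc1ccccc1)c1ccc(OCc2ccccc2)cc1 | intermediate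
6 | 3-(benzyloxy)phenol | Oc1cccc(OCc2ccccc2)c1 | starting material
7 | 5-(benzyloxy)-2-bromophenol | Oc1cc(OCc2ccccc2)ccc1Br | intermediate
8 | [5-(benzyloxy)-2-bromophenoxy]tri(propan-2-yl)silane | CC(C)[Si](Oc1cc(OCc2ccccc2)ccc1Br)(C(C)C)C(C)C | intermediate
9 | [5-(benzyloxy)-2-(4,4,5,5-tetramethyl-1,3,2-dioxaborolan-2-yl)phenoxy]tri(propan-2-yl)silane | CC(C)[Si](Oc1cc(OCc2ccccc2)ccc1B1OC(C)(C)C(C)(C)O1)(C(C)C)C(C)C | intermediate
10 | (3R)-3-[2-(allyloxy)-4,6-bis(benzyloxy)phenyl]-1-[4-(benzyloxy)phenyl]-3-{4-(benzyloxy)-2-[(triisopropylsilyl)oxy]phenyl}propan-1-one | O=C(C[C@@H](c1c(OCC=C)cc(OCc2ccccc2)cc1OCc1ccccc1)c1ccc(OCc2ccccc2)cc1O[Si](C(C)C)(C(C)C)C(C)C)c1ccc(OCc2ccccc2)cc1 | intermediate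
11 | (1R,3R)-3-[2-(allyloxy)-4,6-bis(benzyloxy)phenyl]-1-[4-(benzyloxy)phenyl]-3-{4-(benzyloxy)-2-[(triisopropylsilyl)oxy]phenyl}propan-1-ol | O[C@H](C[C@@H](c1c(OCC=C)cc(OCc2ccccc2)cc1OCc1ccccc1)c1ccc(OCc2ccccc2)cc1O[Si](C(C)C)(C(C)C)C(C)C)c1ccc(OCc2ccccc2)cc1 | intermediate
12 | 5-(benzyloxy)-2-{(1R,3R)-1-[2-(allyloxy)-4,6-bis(benzyloxy)phenyl]-3-[4-(benzyloxy)phenyl]-3-hydroxypropyl}phenol | O[C@H](C[C@@H](c1c(OCC=C)cc(OCc2ccccc2)cc1OCc1ccccc1)c1ccc(OCc2ccccc2)cc1O)c1ccc(OCc2ccccc2)cc1 | intermediate
13 | (2S,4R)-4-[2-(allyloxy)-4,6-bis(benzyloxy)phenyl]-7-(benzyloxy)-2-[4-(benzyloxy)phenyl]chromane | c1ccccc1COc1ccc([C@@H]2C[C@@H](c3c(OCc4ccccc4)cc(OCc4ccccc4)cc3OCC=C)c3ccc(OCc4ccccc4)cc3O2)cc1 | intermediate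
14 | 3,5-bis(benzyloxy)-2-{(2S,4R)-7-(benzyloxy)-2-[4-(benzyloxy)phenyl]chroman-4-yl}phenol | c1ccccc1COc1ccc([C@@H]2C[C@@H](c3c(OCc4ccccc4)cc(OCc4ccccc4)cc3O)c3ccc(OCc4ccccc4)cc3O2)cc1 | intermediate
15 | 4-(benzyloxy)benzaldehyde | O=Cc1ccc(OCc2ccccc2)cc1 | starting material
16 | rac-1-[4-(benzyloxy)phenyl]prop-2-en-1-ol | C=CC(O)c1ccc(OCc2ccccc2)cc1 | intermediate
17 | (S)-[4-(benzyloxy)phenyl][(2R)-oxiran-2-yl]methanol (erythro) | O[C@@H](c1ccc(OCc2ccccc2)cc1)[C@H]1CO1 | intermediate
18 | (2S,4R)-7-(benzyloxy)-2-[4-(benzyloxy)phenyl]-4-[2,4-bis(benzyloxy)-6-{(R)-[4-(benzyloxy)phenyl][(2R)-oxiran-2-yl]methoxy}phenyl]chromane | c1ccccc1COc1ccc([C@@H]2C[C@@H](c3c(OCc4ccccc4)cc(OCc4ccccc4)cc3O[C@H](c3ccc(OCc4ccccc4)cc3)[C@H]3CO3)c3ccc(OCc4ccccc4)cc3O2)cc1 | intermediate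
19 | (2R,3R)-5,7-bis(benzyloxy)-8-{(2S,4R)-7-(benzyloxy)-2-[4-(benzyloxy)phenyl]chroman-4-yl}-2-[4-(benzyloxy)phenyl]chroman-3-ol | c1ccccc1COc1ccc([C@@H]2C[C@@H](c3c(OCc4ccccc4)cc(OCc4ccccc4)c4c3O[C@H](c3ccc(OCc5ccccc5)cc3)[C@H](O)C4)c3ccc(OCc4ccccc4)cc3O2)cc1 | intermediate
20 | (2R,3R)-8-[(2S,4R)-7-hydroxy-2-(4-hydroxyphenyl)chroman-4-yl]-2-(4-hydroxyphenyl)chromane-3,5,7-triol | Oc1ccc([C@@H]2C[C@@H](c3c(O)cc(O)c4c3O[C@H](c3ccc(O)cc3)[C@H](O)C4)c3ccc(O)cc3O2)cc1 | target

## Step count and risk

Total: 16 steps. Longest linear sequence: 11 steps (1, 2, 3, 7, 8, 9, 10, 11, 14, 15, 16).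

**Step 15 (key step).** The most likely failure is heterolysis of the para-benzyloxybenzylic L-C2–O1 bond, or a hydride shift of the activated epoxide, outrunning the arene attack. L-C2 would then lose its configuration or the lower fragment would be detached. The substrate carries more Lewis-basic oxygens and more bulk than the simple aryl ethers for which the cyclisation is known. The fallback replaces the donor on the L-4' oxygen by an acyl group, which destabilises the benzylic cation; the same change steadies the inversion in step 14. It sets out from phenol 14 and returns at 20. 4-Hydroxybenzaldehyde is acylated with pivaloyl chloride to 4-formylphenyl pivalate F1. Vinylmagnesium bromide at −78 °C gives rac-4-(1-hydroxyprop-2-en-1-yl)phenyl pivalate F2, and the kinetic resolution of step 13 gives 4-{(S)-hydroxy[(2R)-oxiran-2-yl]methyl}phenyl pivalate F3. Mitsunobu coupling with 14 gives the L-4'-O-pivaloyl analogue of 18 F4, and cyclisation as in step 15 gives the L-4'-O-pivaloyl analogue of 19 F5. K2CO3 in methanol removes the ester to give the tetra-O-benzyl ether with free L-4' and L-3 hydroxyls F6, and hydrogenolysis as in step 16 gives 20.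

**Step 7.** The most likely failure is slow insertion at the β-carbon, which carries a doubly ortho-substituted, electron-rich aryl group, so that protodeboronation consumes the boronate; the facial sense on so hindered an enone is also less secure than on simple chalcones. The fallback replaces catalyst control by auxiliary control. It sets out from aldehyde 3 and bromide 8 and returns at ketone 10. Doebner–Knoevenagel condensation of 3 with malonic acid gives (E)-3-[2-(allyloxy)-4,6-bis(benzyloxy)phenyl]prop-2-enoic acid F7. Acylation of (S)-4-phenyl-1,3-oxazolidin-2-one through the mixed pivalic anhydride gives (4S)-3-{(E)-3-[2-(allyloxy)-4,6-bis(benzyloxy)phenyl]prop-2-enoyl}-4-phenyl-1,3-oxazolidin-2-one F8. Bromide 8 and magnesium give {4-(benzyloxy)-2-[(triisopropylsilyl)oxy]phenyl}magnesium bromide F9. With CuBr·SMe2 this adds to the chelated imide on the face away from the phenyl group and gives the (3R) adduct, (4S)-3-{(3R)-3-[2-(allyloxy)-4,6-bis(benzyloxy)phenyl]-3-[4-(benzyloxy)-2-(triisopropylsilyloxy)phenyl]propanoyl}-4-phenyl-1,3-oxazolidin-2-one F10. AlMe3 with N,O-dimethylhydroxylamine hydrochloride gives the Weinreb amide (3R)-3-[2-(allyloxy)-4,6-bis(benzyloxy)phenyl]-3-[4-(benzyloxy)-2-(triisopropylsilyloxy)phenyl]-N-methoxy-N-methylpropanamide F11, and 4-(benzyloxy)phenylmagnesium bromide converts it into 10.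

**Step 13.** The most likely failure is ionisation or alkoxide opening of the electron-rich benzylic substrate and product on the Lewis-acidic titanium centre, together with insufficient enantiomeric enrichment, since a kinetic resolution enriches its product less than its recovered substrate. The fallback separates resolution from epoxidation. It sets out from 16 and returns at 17. Immobilised Candida antarctica lipase B with vinyl acetate acylates the (R) enantiomer to (R)-1-[4-(benzyloxy)phenyl]prop-2-en-1-yl acetate F12. K2CO3 in methanol gives (R)-1-[4-(benzyloxy)phenyl]prop-2-en-1-ol F13. Hydroxyl-directed epoxidation with VO(acac)2 and t-BuOOH, which favours the erythro isomer for vinyl carbinols, gives 17 after removal of the threo isomer.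

**Step 4.** The most likely failure is bromination para to the hydroxyl (ortho to the benzyloxy group) or double bromination, since both oxygens activate the ring. The fallback changes the directing group. It sets out from 6 and returns at 7. Acetylation gives 3-(benzyloxy)phenyl acetate F14, in which the benzyloxy group is the only strong donor. NBS in acetonitrile then brominates para to it and gives 5-(benzyloxy)-2-bromophenyl acetate F15, and K2CO3 in methanol gives 7.

Further compounds

F1 | step 15 | 4-formylphenyl pivalate | CC(C)(C)C(=O)Oc1ccc(C=O)cc1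
F2 | step 15 | rac-4-(1-hydroxyprop-2-en-1-yl)phenyl pivalate | CC(C)(C)C(=O)Oc1ccc(C(O)C=C)cc1
F3 | step 15 | 4-{(S)-hydroxy[(2R)-oxiran-2-yl]methyl}phenyl pivalate | CC(C)(C)C(=O)Oc1ccc([C@H](O)[C@H]2CO2)cc1
F4 | step 15 | L-4'-O-pivaloyl analogue of 18 | c1ccccc1COc1ccc([C@@H]2C[C@@H](c3c(OCc4ccccc4)cc(OCc4ccccc4)cc3O[C@H](c3ccc(OC(=O)C(C)(C)C)cc3)[C@H]3CO3)c3ccc(OCc4ccccc4)cc3O2)cc1
F5 | step 15 | L-4'-O-pivaloyl analogue of 19 | c1ccccc1COc1ccc([C@@H]2C[C@@H](c3c(OCc4ccccc4)cc(OCc4ccccc4)c4c3O[C@H](c3ccc(OC(=O)C(C)(C)C)cc3)[C@H](O)C4)c3ccc(OCc4ccccc4)cc3O2)cc1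
F6 | step 15 | tetra-O-benzyl ether of 20 with free L-4' and L-3 hydroxyls | c1ccccc1COc1ccc([C@@H]2C[C@@H](c3c(OCc4ccccc4)cc(OCc4ccccc4)c4c3O[C@H](c3ccc(O)cc3)[C@H](O)C4)c3ccc(OCc4ccccc4)cc3O2)cc1
F7 | step 7 | (E)-3-[2-(allyloxy)-4,6-bis(benzyloxy)phenyl]prop-2-enoic acid | OC(=O)/C=C/c1c(OCC=C)cc(OCc2ccccc2)cc1OCc1ccccc1
F8 | step 7 | (4S)-3-{(E)-3-[2-(allyloxy)-4,6-bis(benzyloxy)phenyl]prop-2-enoyl}-4-phenyl-1,3-oxazolidin-2-one | O=C(/C=C/c1c(OCC=C)cc(OCc2ccccc2)cc1OCc1ccccc1)N1[C@@H](c2ccccc2)COC1=O
F9 | step 7 | {4-(benzyloxy)-2-[(triisopropylsilyl)oxy]phenyl}magnesium bromide | CC(C)[Si](Oc1cc(OCc2ccccc2)ccc1[Mg]Br)(C(C)C)C(C)C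
F10 | step 7 | (4S)-3-{(3R)-3-[2-(allyloxy)-4,6-bis(benzyloxy)phenyl]-3-[4-(benzyloxy)-2-(triisopropylsilyloxy)phenyl]propanoyl}-4-phenyl-1,3-oxazolidin-2-one | O=C(C[C@@H](c1c(OCC=C)cc(OCc2ccccc2)cc1OCc1ccccc1)c1ccc(OCc2ccccc2)cc1O[Si](C(C)C)(C(C)C)C(C)C)N1[C@@H](c2ccccc2)COC1=O
F11 | step 7 | (3R)-3-[2-(allyloxy)-4,6-bis(benzyloxy)phenyl]-3-[4-(benzyloxy)-2-(triisopropylsilyloxy)phenyl]-N-methoxy-N-methylpropanamide | CON(C)C(=O)C[C@@H](c1c(OCC=C)cc(OCc2ccccc2)cc1OCc1ccccc1)c1ccc(OCc2ccccc2)cc1O[Si](C(C)C)(C(C)C)C(C)C
F12 | step 13 | (R)-1-[4-(benzyloxy)phenyl]prop-2-en-1-yl acetate | C=C[C@@H](OC(C)=O)c1ccc(OCc2ccccc2)cc1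
F13 | step 13 | (R)-1-[4-(benzyloxy)phenyl]prop-2-en-1-ol | C=C[C@@H](O)c1ccc(OCc2ccccc2)cc1
F14 | step 4 | 3-(benzyloxy)phenyl acetate | CC(=O)Oc1cccc(OCc2ccccc2)c1
F15 | step 4 | 5-(benzyloxy)-2-bromophenyl acetate | CC(=O)Oc1cc(OCc2ccccc2)ccc1Br
A1 | alternative 1 | (1R,3R)-3-(4-benzyloxy-2-pivaloyloxyphenyl)-1-(4-benzyloxyphenyl)-1-(tert-butyldimethylsilyloxy)-3-(tetra-O-benzylepiafzelechin-8-yl)propane | c1ccccc1COc1ccc([C@H](O[Si](C)(C)C(C)(C)C)C[C@@H](c2c(OCc3ccccc3)cc(OCc3ccccc3)c3c2O[C@H](c2ccc(OCc4ccccc4)cc2)[C@H](OCc2ccccc2)C3)c2ccc(OCc3ccccc3)cc2OC(=O)C(C)(C)C)cc1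
A2 | alternative 1 | [(2R,3R)-3,5,7-tris(benzyloxy)-2-(4-benzyloxyphenyl)chroman-8-yl]boronic acid | OB(O)c1c(OCc2ccccc2)cc(OCc2ccccc2)c2c1O[C@H](c1ccc(OCc3ccccc3)cc1)[C@H](OCc1ccccc1)C2
A3 | alternative 2 | (4R)-7-benzyloxy-4-(tetra-O-benzylepiafzelechin-8-yl)chroman-2-one | O=C1C[C@@H](c2c(OCc3ccccc3)cc(OCc3ccccc3)c3c2O[C@H](c2ccc(OCc4ccccc4)cc2)[C@H](OCc2ccccc2)C3)c2ccc(OCc3ccccc3)cc2O1
A4 | alternative 2 | (3R)-6-benzyloxy-3-(tetra-O-benzylepiafzelechin-8-yl)indan-1-one | O=C1C[C@@H](c2c(OCc3ccccc3)cc(OCc3ccccc3)c3c2O[C@H](c2ccc(OCc4ccccc4)cc2)[C@H](OCc2ccccc2)C3)c2ccc(OCc3ccccc3)cc12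
A5 | alternative 3 | tetra-O-benzyl L-4'-O-pivaloyl derivative of 20 with free L-3 hydroxyl | c1ccccc1COc1ccc([C@@H]2C[C@@H](c3c(OCc4ccccc4)cc(OCc4ccccc4)c4c3O[C@H](c3ccc(OC(=O)C(C)(C)C)cc3)[C@H](O)C4)c3ccc(OCc4ccccc4)cc3O2)cc1
A6 | alternative 3 | 3,5-bis(benzyloxy)-2-{(2S,4R)-7-(benzyloxy)-2-[4-(benzyloxy)phenyl]chroman-4-yl}-6-{[(2R,3S)-3-(4-pivaloyloxyphenyl)oxiran-2-yl]methyl}phenol | c1ccccc1COc1ccc([C@@H]2C[C@@H](c3c(OCc4ccccc4)cc(OCc4ccccc4)c(C[C@H]4O[C@H]4c4ccc(OC(=O)C(C)(C)C)cc4)c3O)c3ccc(OCc4ccccc4)cc3O2)cc1
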